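**Assumption:** the target has no stereocentre and no stereogenic double bond, so "single enantiomer" is taken to mean the one achiral compound drawn.

**Retrosynthetic overview**
1. Target 4 is the ester of a C28 fatty acid and benzyl alcohol. No ring is formed in the route; the phenyl ring is bought with benzyl alcohol.
2. Single disconnection: the benzylic C–O bond of the ester, giving octacosanoate (from acid 1) and a benzyl cation equivalent (from alcohol 2).
3. Forward: one catalytic dehydrative O-benzylation of 1 with 2; water is the only by-product.

Catalyst for step 1 (commercial, used as bought): 2,3-diphenylcyclopropenone, O=C1C(c2ccccc2)=C1c1ccccc1.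

**Step 1**
Reactants: 1 octacosanoic acid (1.0 equiv); 2 benzyl alcohol (1.1 equiv)
Product: 4 benzyl octacosanoate, via benzyloxycyclopropenium octacosanoate 3 (not isolated)
Conditions: 2,3-diphenylcyclopropenone (10 mol%), PhMe (0.3 M), reflux, Dean–Stark with 4 Å MS in the side arm, 24 h; hot filtration through a short SiO2 pad, recrystallisation from acetone
Reagents that add atoms: none
Why: Proposed new method: activator-free aromatic-cation catalysis of a dehydrative, Mitsunobu-type O-benzylation — with water removed azeotropically the cyclopropenone C=O condenses with 2 to the 2π-aromatic benzyloxycyclopropenium ion, which is stable enough (unlike an ordinary oxocarbenium ion) that the weak acid 1, as its hydrogen-bonded dimer, is the only proton source needed and becomes the carboxylate counter-ion of ion pair 3, and this carboxylate then attacks the benzylic CH2 by SN2, forming the benzylic C–O bond of 4 and releasing neutral diphenylcyclopropenone for the next turnover (an acyl-transfer collapse of the same adducts would also give 4); no stereocentre is formed; the closest known reaction types are the cyclopropenone-catalysed chlorodehydration of alcohols, which needs stoichiometric oxalyl chloride to make the cation, and the redox-neutral phosphine-oxide-catalysed Mitsunobu esterification, which needs strongly acidic pronucleophiles.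

**Compound list**
1 | octacosanoic acid (montanic acid) | CCCCCCCCCCCCCCCCCCCCCCCCCCCC(=O)O | starting material
2 | benzyl alcohol | OCc1ccccc1 | starting material
3 | 1-(benzyloxy)-2,3-diphenylcyclopropenylium octacosanoate (catalyst-bound ion pair) | CCCCCCCCCCCCCCCCCCCCCCCCCCCC(=O)[O-].C(O[C+]1C(c2ccccc2)=C1c1ccccc1)c1ccccc1 | intermediate
4 | benzyl octacosanoate | CCCCCCCCCCCCCCCCCCCCCCCCCCCC(=O)OCc1ccccc1 | target

**Totals**
Total step count: 1. Longest linear sequence: 1 step.

**Steps most likely to fail**
The route has a single step, so the ranking has one entry.

Step 1 (the proposed new method). The risks are:
- The fatty acid (pKa about 4.8) may form the benzyloxycyclopropenium ion too slowly at 111 °C, so turnover stalls.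
- The catalyst may be lost by ring-opening (addition of carboxylate or alcohol at C2/C3, giving α-phenylcinnamic derivatives) or by decarbonylation to diphenylacetylene.
- Benzyl alcohol may capture the cation and give dibenzyl ether.

Fallback with known chemistry: the fallback sets out from 1. Acid 1 is stirred with caesium carbonate (1.0 equiv) in DMF–THF 1:1 at 70 °C to give caesium octacosanoate F1 in the flask. Benzyl bromide (BrCc1ccccc1, 1.1 equiv) is then added and the mixture is kept at 70 °C for about 6 h. This is a classical carboxylate SN2 O-alkylation: the benzyl group comes from a halide electrophile, not from catalytic activation of the alcohol. It gives the ester directly and so comes back to the route at 4. Aqueous work-up and recrystallisation from acetone follow.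

**Further compounds**
F1 | step 1 | caesium octacosanoate | CCCCCCCCCCCCCCCCCCCCCCCCCCCC(=O)[O-].[Cs+]
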